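The route rests on cutting the C-4–C-4a bond of the 4',7-dihydroxyflavan unit. C-4 is a diarylmethine that also carries C-8 of epicatechin, a carbon flanked by the C-7 oxygen and by the pyran oxygen on C-8a. A C-4 cation can therefore be held by epicatechin ring D (its phloroglucinol ring) while flavan ring A serves as the nucleophile. A single acid-triggered cycloalkylation forms C-4–C-4a, closes ring C and sets C-4 cis to the C-2 aryl group. The precursor is an open-chain 1,3-diarylpropan-1-ol. Perbenzylated epicatechin sits on its carbinol carbon, and its C-3 carries a stereodefined 3-benzyloxyphenyl ether beside a 4-pivaloyloxyphenyl ring.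

Key step: step 9

Remark: the target SMILES reads as (2S,4S), that is 2,4-cis, in the flavan unit (rings A, B, C) and as (2R,3R) in the epicatechin unit (ring D phloroglucinol, ring E catechol, ring F pyran), so the latter is taken from natural (−)-epicatechin.

**Fragment 1 (steps 1–3)**

Step 1
Reactants: 1 (−)-epicatechin
Product: 2 (2R,3R)-5,7,3',4'-tetra-O-benzylepicatechin (3-OH free)
Conditions: BnBr (4.4 equiv), K2CO3 (5 equiv), DMF, 0 °C to rt, Ar
Reagents that add atoms: benzyl bromide, BrCc1ccccc1
Why: Williamson ether synthesis in which carbonate deprotonates only the four phenols and leaves the secondary C-3 alcohol alone, while the cold start under argon limits C-benzylation of ring D and base-induced opening of ring F, so that both stereocentres of 1 are carried over unchanged.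

Step 2
Reactants: 2 (2R,3R)-5,7,3',4'-tetra-O-benzylepicatechin
Product: 3 (2R,3R)-8-bromo-5,7,3',4'-tetra-O-benzylepicatechin
Conditions: NBS (1.0 equiv), CH2Cl2, −40 °C to rt
Reagents that add atoms: N-bromosuccinimide, O=C1CCC(=O)N1Br
Why: Electrophilic aromatic bromination, which should go to ring D as the most electron-rich ring and there to C-8, the more nucleophilic of its two free positions in 5,7-di-O-benzylated flavan-3-ols, with one equivalent of NBS at low temperature stopping at the monobromide.

Step 3
Reactants: 3 (2R,3R)-8-bromo-5,7,3',4'-tetra-O-benzylepicatechin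
Product: 4 (2R,3R)-8-bromo-3,5,7,3',4'-penta-O-benzylepicatechin
Conditions: NaH, BnBr, DMF, 0 °C to rt
Reagents that add atoms: benzyl bromide, BrCc1ccccc1
Why: Williamson ether synthesis on the sodium alkoxide, which removes the last acidic proton before the halogen–metal exchange and touches neither the aryl bromide nor the two stereocentres.

**Fragment 2 (steps 4–7)**

Step 4
Reactants: 5 4-hydroxybenzaldehyde
Product: 6 4-formylphenyl pivalate
Conditions: PivCl, Et3N, DMAP (cat.), CH2Cl2, 0 °C to rt
Reagents that add atoms: pivaloyl chloride, CC(C)(C)C(=O)Cl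
Why: DMAP-catalysed O-acylation of the phenol, which turns the strongly donating ring B oxygen into a nearly neutral substituent and gives an ester hindered enough to outlast the later organometallic step.

Step 5
Reactants: 6 4-formylphenyl pivalate
Product: 7 (R)-4-(1-hydroxybut-3-en-1-yl)phenyl pivalate
Conditions: (R)-BINOL (20 mol %), Ti(OiPr)4 (10 mol %), 4 Å MS, allylSnBu3 (1.2 equiv), CH2Cl2, −20 °C
Reagents that add atoms: allyltributylstannane, C=CC[Sn](CCCC)(CCCC)CCCC
Why: Keck asymmetric allylation, in which the (R)-BINOL–titanium Lewis acid binds the aldehyde and exposes its Re face to the stannane, so that the (R)-carbinol is set under neutral conditions that spare the aryl ester, and any minor enantiomer becomes a separable diastereomer after the union with the epicatechin fragment.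

Step 6
Reactants: 7 (R)-4-(1-hydroxybut-3-en-1-yl)phenyl pivalate, 8 3-(benzyloxy)phenol
Product: 9 (S)-4-{1-[3-(benzyloxy)phenoxy]but-3-en-1-yl}phenyl pivalate
Conditions: PPh3, DIAD, toluene, −10 °C to rt
Reagents that add atoms: none
Why: Mitsunobu etherification, in which the phenol displaces the oxyphosphonium leaving group by SN2 with inversion from (R) to (S), the non-donating pivaloyloxy group on ring B and the cold non-polar medium holding back an SN1 leak that would erode the configuration.

Step 7
Reactants: 9 (S)-4-{1-[3-(benzyloxy)phenoxy]but-3-en-1-yl}phenyl pivalate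
Product: 11 (S)-4-{1-[3-(benzyloxy)phenoxy]-3-oxopropyl}phenyl pivalate, via secondary ozonide 10 (not isolated)
Conditions: O3/O2, Sudan Red 7B (indicator), CH2Cl2, −78 °C; PPh3, −78 °C to rt; rapid filtration through silica
Reagents that add atoms: ozone, [O-][O+]=O
Why: Ozonolysis by the Criegee sequence with reductive work-up, in which the terminal alkene reacts far faster than the alkoxyarenes, the dye signals the end point before excess ozone builds up, and the neutral phosphine reduction avoids β-elimination of the aryloxide, so that the stereocentre is untouched.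

**Union, key step and end game (steps 8–11)**

Step 8
Reactants: 4 (2R,3R)-8-bromo-3,5,7,3',4'-penta-O-benzylepicatechin, 11 (S)-4-{1-[3-(benzyloxy)phenoxy]-3-oxopropyl}phenyl pivalate
Product: 14 (3S)-3-[3-(benzyloxy)phenoxy]-3-[4-(pivaloyloxy)phenyl]-1-(penta-O-benzylepicatechin-8-yl)propan-1-ol (both C-1 epimers), via aryllithium 12 (not isolated), via arylcerium dichloride 13 (not isolated)
Conditions: 4 (1.2 equiv), n-BuLi (1.15 equiv), THF, −78 °C; anhydrous CeCl3 (1.3 equiv), −78 °C; 11 (1.0 equiv), −78 °C; aq. pH 7 buffer; Et3N-deactivated silica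
Reagents that add atoms: none
Why: Bromine–lithium exchange, transmetalation and organocerium 1,2-addition, in which the weakly basic and oxophilic arylcerium adds to the aldehyde instead of enolising it (which would expel the β-aryloxide) or attacking the hindered pivalate, and the new carbinol centre needs no control because step 9 erases it.

Step 9
Reactants: 14 (3S)-3-[3-(benzyloxy)phenoxy]-3-[4-(pivaloyloxy)phenyl]-1-(penta-O-benzylepicatechin-8-yl)propan-1-ol (both C-1 epimers)
Product: 15 (2S,4S)-7-(benzyloxy)-4-(penta-O-benzylepicatechin-8-yl)-2-[4-(pivaloyloxy)phenyl]chroman (2,4-cis; the 4'-O-pivaloyl hexa-O-benzyl ether of the target)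
Conditions: BF3·OEt2 (0.3 equiv), 4 Å MS, CH2Cl2 (0.005 M), −78 to −40 °C; Et3N quench
Reagents that add atoms: none
Why: BF3 (and the BF3·OH2 formed as water is released) ionises either carbinol epimer to one planar benzylic cation whose charge is shared by the C-5 and C-7 benzyloxy oxygens and the pyran oxygen of ring D, the tethered 3-benzyloxyphenyl ether attacks it, and proton loss restores aromaticity so that the C-4–C-4a bond is not given back. The closest known reaction type is the acid-promoted intramolecular Friedel–Crafts cycloalkylation of 3-aryloxy-1-arylpropan-1-ols to 4-arylchromans. Ring C closes as a six-membered ring, 6-exo-trig at the cationic carbon (the exocyclic C=C of its quinone-methide resonance form stays outside the new ring) and endo with respect to the C-4a–C-8a bond of the arene, through a chair-like array. The new C-4 centre is controlled by the existing C-2 centre: with the C-2 aryl group equatorial, the bulky ring D takes the pseudo-equatorial site rather than a 1,3-diaxial contact with H-2, which should give the 2,4-cis, (4S) product from both carbinol epimers. Regioselectivity is needed between the two carbons ortho to the ether oxygen, and the one para to benzyloxy is at least as activated and far less crowded than the carbon wedged between the two oxygens. Chemoselectivity is needed between the two benzylic C–O bonds, and the tri-oxygenated ring D set against the pivaloyloxy-deactivated ring B makes the carbinol ionise first, while substoichiometric acid, low temperature and high dilution hold back C-2–O cleavage, proton loss from C-3 and intermolecular attack at C-6 of ring D.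

Step 10
Reactants: 15 (2S,4S)-7-(benzyloxy)-4-(penta-O-benzylepicatechin-8-yl)-2-[4-(pivaloyloxy)phenyl]chroman
Product: 16 (2S,4S)-7-(benzyloxy)-2-(4-hydroxyphenyl)-4-(penta-O-benzylepicatechin-8-yl)chroman
Conditions: DIBAL-H (3 equiv), CH2Cl2, −78 °C; aq. potassium sodium tartrate
Reagents that add atoms: none
Why: Reductive cleavage of the aryl ester by hydride (ester reduction with DIBAL-H), which gives an aluminium phenoxide and neopentyl alcohol at −78 °C without touching the benzyl ethers or the two pyran rings, and which avoids a free 4'-phenoxide in warm protic base that could open ring C through a para-quinone methide and scramble C-2.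

Step 11
Reactants: 16 (2S,4S)-7-(benzyloxy)-2-(4-hydroxyphenyl)-4-(penta-O-benzylepicatechin-8-yl)chroman
Product: 17 (2R,3R)-2-(3,4-dihydroxyphenyl)-8-[(2S,4S)-7-hydroxy-2-(4-hydroxyphenyl)chroman-4-yl]chroman-3,5,7-triol (CNP0298337.1)
Conditions: H2 (1 atm), Pd(OH)2/C, THF/MeOH (1:1), rt; filtration under Ar
Reagents that add atoms: none
Why: Catalytic hydrogenolysis of the six O-benzyl groups, whose exocyclic benzylic C–O bonds are cleaved much faster at 1 atm than the endocyclic C-2–O bonds of rings C and F or the diarylmethine C-4, as is usual for benzylated flavan-3-ol oligomers, so that all four stereocentres persist.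

**Compound list**

1 | (−)-epicatechin, (2R,3R) | Oc1cc(O)c2c(c1)O[C@H](c1ccc(O)c(O)c1)[C@H](O)C2 | starting material
2 | (2R,3R)-5,7,3',4'-tetra-O-benzylepicatechin | c1c(OCc2ccccc2)cc(OCc2ccccc2)c2c1O[C@H](c1ccc(OCc3ccccc3)c(OCc3ccccc3)c1)[C@H](O)C2 | intermediate
3 | (2R,3R)-8-bromo-5,7,3',4'-tetra-O-benzylepicatechin | Brc1c(OCc2ccccc2)cc(OCc2ccccc2)c2c1O[C@H](c1ccc(OCc3ccccc3)c(OCc3ccccc3)c1)[C@H](O)C2 | intermediate
4 | (2R,3R)-8-bromo-3,5,7,3',4'-penta-O-benzylepicatechin | Brc1c(OCc2ccccc2)cc(OCc2ccccc2)c2c1O[C@H](c1ccc(OCc3ccccc3)c(OCc3ccccc3)c1)[C@H](OCc1ccccc1)C2 | intermediate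
5 | 4-hydroxybenzaldehyde | O=Cc1ccc(O)cc1 | starting material
6 | 4-formylphenyl pivalate | CC(C)(C)C(=O)Oc1ccc(C=O)cc1 | intermediate
7 | (R)-4-(1-hydroxybut-3-en-1-yl)phenyl pivalate | CC(C)(C)C(=O)Oc1ccc([C@H](O)CC=C)cc1 | intermediate
8 | 3-(benzyloxy)phenol | Oc1cccc(OCc2ccccc2)c1 | starting material
9 | (S)-4-{1-[3-(benzyloxy)phenoxy]but-3-en-1-yl}phenyl pivalate | CC(C)(C)C(=O)Oc1ccc([C@@H](Oc2cccc(OCc3ccccc3)c2)CC=C)cc1 | intermediate
10 | secondary ozonide (3-substituted 1,2,4-trioxolane) of 9, ring carbon unassigned | CC(C)(C)C(=O)Oc1ccc([C@@H](Oc2cccc(OCc3ccccc3)c2)CC2OCOO2)cc1 | intermediate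
11 | (S)-4-{1-[3-(benzyloxy)phenoxy]-3-oxopropyl}phenyl pivalate | CC(C)(C)C(=O)Oc1ccc([C@@H](Oc2cccc(OCc3ccccc3)c2)CC=O)cc1 | intermediate
12 | (penta-O-benzylepicatechin-8-yl)lithium | [Li]c1c(OCc2ccccc2)cc(OCc2ccccc2)c2c1O[C@H](c1ccc(OCc3ccccc3)c(OCc3ccccc3)c1)[C@H](OCc1ccccc1)C2 | intermediate
13 | (penta-O-benzylepicatechin-8-yl)cerium dichloride | Cl[Ce](Cl)c1c(OCc2ccccc2)cc(OCc2ccccc2)c2c1O[C@H](c1ccc(OCc3ccccc3)c(OCc3ccccc3)c1)[C@H](OCc1ccccc1)C2 | intermediate
14 | (3S)-3-[3-(benzyloxy)phenoxy]-3-[4-(pivaloyloxy)phenyl]-1-(penta-O-benzylepicatechin-8-yl)propan-1-ol, both C-1 epimers | CC(C)(C)C(=O)Oc1ccc([C@@H](Oc2cccc(OCc3ccccc3)c2)CC(O)c2c(OCc3ccccc3)cc(OCc3ccccc3)c3c2O[C@H](c2ccc(OCc4ccccc4)c(OCc4ccccc4)c2)[C@H](OCc2ccccc2)C3)cc1 | intermediate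
15 | (2S,4S)-7-(benzyloxy)-4-(penta-O-benzylepicatechin-8-yl)-2-[4-(pivaloyloxy)phenyl]chroman, 2,4-cis | CC(C)(C)C(=O)Oc1ccc([C@@H]2C[C@H](c3c(OCc4ccccc4)cc(OCc4ccccc4)c4c3O[C@H](c3ccc(OCc5ccccc5)c(OCc5ccccc5)c3)[C@H](OCc3ccccc3)C4)c3ccc(OCc4ccccc4)cc3O2)cc1 | intermediate
16 | (2S,4S)-7-(benzyloxy)-2-(4-hydroxyphenyl)-4-(penta-O-benzylepicatechin-8-yl)chroman | Oc1ccc([C@@H]2C[C@H](c3c(OCc4ccccc4)cc(OCc4ccccc4)c4c3O[C@H](c3ccc(OCc5ccccc5)c(OCc5ccccc5)c3)[C@H](OCc3ccccc3)C4)c3ccc(OCc4ccccc4)cc3O2)cc1 | intermediate
17 | (2R,3R)-2-(3,4-dihydroxyphenyl)-8-[(2S,4S)-7-hydroxy-2-(4-hydroxyphenyl)chroman-4-yl]chroman-3,5,7-triol | Oc1ccc([C@@H]2C[C@H](c3c(O)cc(O)c4c3O[C@H](c3ccc(O)c(O)c3)[C@H](O)C4)c3ccc(O)cc3O2)cc1 | target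

**Step count**

Total step count: 11.
Longest linear sequence: 8 (steps 4 to 11, from 5).

**Steps most likely to fail**

1. **Step 9.**
 - What may go wrong: facial discrimination at the planar cation may be weak, because peri strain against H-5 competes with the 1,3-diaxial penalty. Proton loss from C-3 followed by departure of the aryloxide, and intermolecular alkylation, are the other failure processes.
 - Fallback: set C-4 by hydride delivery to a preformed ring C instead of by ring closure. It sets out from 11. Pinnick oxidation (NaClO2, NaH2PO4, 2-methyl-2-butene, t-BuOH/H2O) should give the carboxylic acid F1. Trifluoroacetic anhydride in CH2Cl2 at 0 °C should close it by intramolecular Friedel–Crafts acylation, para to benzyloxy, to the (2S)-flavanone F2. Addition of arylcerium 13 in THF at −78 °C should give the tertiary flavan-4-ol F3. Ionic reduction (Et3SiH, CF3CO2H, CH2Cl2, −78 to −20 °C) then passes through the ring C cation. That cation should take up hydride pseudo-axially on the face of H-2, trans to the C-2 aryl group, which leaves ring D cis. The route is rejoined at 15.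

2. **Step 8.**
 - What may go wrong: enolisation of the aldehyde followed by expulsion of the β-aryloxide, sluggish addition of the doubly ortho-substituted aryl-metal, or acyl attack at the pivalate.
 - Fallback: acylate a non-basic arylzinc and then reduce the ketone. It sets out from 11 and 12. Compound 11 is oxidised as above to the carboxylic acid F1, and (COCl)2 with catalytic DMF in CH2Cl2 should give the acid chloride F4. Compound 12 is transmetalated with ZnCl2 to the arylzinc chloride F5. A Pd(PPh3)4-catalysed Negishi acylation in THF should join the two to the β-aryloxy ketone F6. Luche reduction (NaBH4, CeCl3·7H2O, MeOH/THF, −40 °C) comes back to the route at 14.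

3. **Step 6.**
 - What may go wrong: partial ionisation of the activated benzylic alcohol with erosion of configuration, or elimination toward the conjugated diene.
 - Fallback: form the oxygen–aryl bond instead of the oxygen–alkyl bond, so that no bond at the stereocentre is broken. It sets out from 6. Keck allylation with (S)-BINOL should give the (S)-homoallylic alcohol F7. Ullmann-type C–O coupling with commercial 1-benzyloxy-3-iodobenzene (CuI, 3,4,7,8-tetramethyl-1,10-phenanthroline, Cs2CO3, toluene, 110 °C) should arylate the oxygen with retention. The route is rejoined at 9.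

**Further compounds**

F1 | step 9 | (3S)-3-[3-(benzyloxy)phenoxy]-3-[4-(pivaloyloxy)phenyl]propanoic acid | CC(C)(C)C(=O)Oc1ccc([C@@H](Oc2cccc(OCc3ccccc3)c2)CC(=O)O)cc1
F2 | step 9 | (2S)-7-(benzyloxy)-2-[4-(pivaloyloxy)phenyl]chroman-4-one | CC(C)(C)C(=O)Oc1ccc([C@@H]2CC(=O)c3ccc(OCc4ccccc4)cc3O2)cc1
F3 | step 9 | (2S)-7-(benzyloxy)-4-(penta-O-benzylepicatechin-8-yl)-2-[4-(pivaloyloxy)phenyl]chroman-4-ol, C-4 unassigned | CC(C)(C)C(=O)Oc1ccc([C@@H]2CC(O)(c3c(OCc4ccccc4)cc(OCc4ccccc4)c4c3O[C@H](c3ccc(OCc5ccccc5)c(OCc5ccccc5)c3)[C@H](OCc3ccccc3)C4)c3ccc(OCc4ccccc4)cc3O2)cc1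
F4 | step 8 | (3S)-3-[3-(benzyloxy)phenoxy]-3-[4-(pivaloyloxy)phenyl]propanoyl chloride | CC(C)(C)C(=O)Oc1ccc([C@@H](Oc2cccc(OCc3ccccc3)c2)CC(=O)Cl)cc1
F5 | step 8 | (penta-O-benzylepicatechin-8-yl)zinc chloride | Cl[Zn]c1c(OCc2ccccc2)cc(OCc2ccccc2)c2c1O[C@H](c1ccc(OCc3ccccc3)c(OCc3ccccc3)c1)[C@H](OCc1ccccc1)C2
F6 | step 8 | (3S)-3-[3-(benzyloxy)phenoxy]-3-[4-(pivaloyloxy)phenyl]-1-(penta-O-benzylepicatechin-8-yl)propan-1-one | CC(C)(C)C(=O)Oc1ccc([C@@H](Oc2cccc(OCc3ccccc3)c2)CC(=O)c2c(OCc3ccccc3)cc(OCc3ccccc3)c3c2O[C@H](c2ccc(OCc4ccccc4)c(OCc4ccccc4)c2)[C@H](OCc2ccccc2)C3)cc1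
F7 | step 6 | (S)-4-(1-hydroxybut-3-en-1-yl)phenyl pivalate | CC(C)(C)C(=O)Oc1ccc([C@@H](O)CC=C)cc1
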